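**Strategy.** Ring C of the target (C1=O, C2–OH, C3–H, C4=O, fused at C4a/C8a) is the enol of a naphthalene-1,2,4-trione, that is, an indane-1,2,3-trione enlarged by the single carbon C3. The route builds trione 21 (7-OMe, 6-aroyl, 5-CH2CO2Me) and inserts C3 with diazomethane, forming C2–C3 and C3–C4 in one operation while the peri methoxy group steers the acyl shift. The trione comes from a phthalate made by Diels–Alder aromatisation and an aryne acyl-alkylation that installs the aroyl and acetate arms together. Afterwards the quinone is masked, the pyranone is grown from the acetate, and global demethylation with aerial oxidation finishes the synthesis.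

Key step: step 12

Remarks on the chemistry:
- Numbering of the target: ring C = C1–C4, ring B = C5–C8, fusion atoms C4a/C8a. The target and all main-route compounds are achiral.
- Diazomethane 22 is taken as a freshly distilled ethereal solution made from commercial N-methyl-N-nitroso-p-toluenesulfonamide and KOH; this reagent preparation is not counted as a step. Step 12 consumes two molecules of it: one supplies C3, the other the O-methyl group at C2.
- Silyl enol ethers 2 and 3 are used as obtained (mixtures of double-bond isomers); their geometry is erased in later steps.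

Step 1
Reactants: 1 methyl acetoacetate
Product: 2 methyl 3-(trimethylsilyloxy)but-2-enoate
Conditions: Me3SiCl, Et3N, hexane, rt
Reagents that add atoms: chlorotrimethylsilane, C[Si](C)(C)Cl
Why: Soft enolisation and O-silylation of the β-keto ester should give the silyl enol ether.

Step 2
Reactants: 2 methyl 3-(trimethylsilyloxy)but-2-enoate
Product: 3 1-methoxy-1,3-bis(trimethylsilyloxy)buta-1,3-diene
Conditions: LiN(CHMe2)2 (commercial solution), THF, −78 °C; Me3SiCl, −78 °C → 0 °C
Reagents that add atoms: chlorotrimethylsilane, C[Si](C)(C)Cl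
Why: γ-Deprotonation to the extended ester dienolate and O-silylation is the standard preparation of this 1,3-bis-silyl enol ether.

Step 3
Reactants: 3 1-methoxy-1,3-bis(trimethylsilyloxy)buta-1,3-diene; 4 dimethyl acetylenedicarboxylate
Product: 5 dimethyl 3,5-dihydroxybenzene-1,2-dicarboxylate (dimethyl 3,5-dihydroxyphthalate)
Conditions: toluene, 0 °C → 60 °C; then 1 M HCl, THF, rt
Reagents that add atoms: none
Why: Diels–Alder addition of the electron-rich diene to the acetylenic diester, then aromatisation by loss of methanol and hydrolytic desilylation, should give the resorcinol diester; the symmetric dienophile leaves no regiochemical question.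

Step 4
Reactants: 5 dimethyl 3,5-dihydroxyphthalate
Product: 6 dimethyl 3,5-dihydroxy-4-iodophthalate
Conditions: I2 (1.0 equiv), NaHCO3, THF/H2O, 0 °C
Reagents that add atoms: iodine, II
Why: Electrophilic iodination of the phenolate should occur at C4, ortho to both hydroxyl groups as is usual for resorcinols under hydrogencarbonate conditions, since C6 is flanked by an ester and the limiting charge of iodine restrains di-iodination.

Step 5
Reactants: 6 dimethyl 3,5-dihydroxy-4-iodophthalate
Product: 8 dimethyl 4-iodo-3-methoxy-5-(methoxymethoxy)phthalate, via mono-MOM ether 7 (not isolated)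
Conditions: MeOCH2Cl (1.05 equiv), K2CO3, DMF, 0 °C; then MeI, 40 °C
Reagents that add atoms: chloromethyl methyl ether, COCCl; iodomethane, CI
Why: Sequential Williamson etherification: the free, more acidic C5 hydroxyl (para to an ester) should be alkylated first by the limiting chloromethyl ether, and the ester-chelated C3 hydroxyl is then methylated on warming with excess iodomethane.

Step 6
Reactants: 8 dimethyl 4-iodo-3-methoxy-5-(methoxymethoxy)phthalate
Product: 9 dimethyl 5-hydroxy-4-iodo-3-methoxyphthalate
Conditions: HCl (2 M), MeOH, 45 °C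
Reagents that add atoms: none
Why: Acid-catalysed acetal exchange with methanol should remove the methoxymethyl group selectively, as the aryl methyl ether, the methyl esters and the aryl iodide are stable to dilute methanolic HCl.

Step 7
Reactants: 9 dimethyl 5-hydroxy-4-iodo-3-methoxyphthalate
Product: 12 dimethyl 3-methoxy-5-{[(trifluoromethyl)sulfonyl]oxy}-4-(trimethylsilyl)phthalate, via O-trimethylsilyl ether 10 (not isolated), via lithium 2-silylphenolate 11 (not isolated)
Conditions: (Me3Si)2NH, THF, 65 °C, evaporate; n-BuLi, THF, −100 °C → −78 °C; Tf2O, −78 °C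
Reagents that add atoms: hexamethyldisilazane, C[Si](C)(C)N[Si](C)(C)C; trifluoromethanesulfonic anhydride, O=S(=O)(OS(=O)(=O)C(F)(F)F)C(F)(F)F
Why: O-Silylation, iodine–lithium exchange, retro-Brook 1,3-shift of silicon from oxygen to the lithiated carbon and O-triflation of the phenolate is the standard entry to 2-silylaryl triflates from 2-halophenols; at −100 °C the exchange and the intramolecular silyl shift should outrun addition to the methyl esters, none of which is ortho to the lithiated carbon.

Step 8
Reactants: 13 3,5-dimethoxytoluene; 14 methyl 3-chloro-3-oxopropanoate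
Product: 15 methyl 3-(2,4-dimethoxy-6-methylphenyl)-3-oxopropanoate
Conditions: AlCl3, CH2Cl2, −10 °C → 0 °C
Reagents that add atoms: none
Why: Friedel–Crafts acylation of the activated arene should take place at C2 (ortho to methyl, para to one methoxy group), the usual site of acylation of this ether, and gives the β-keto ester directly.

Step 9
Reactants: 12 dimethyl 3-methoxy-5-{[(trifluoromethyl)sulfonyl]oxy}-4-(trimethylsilyl)phthalate; 15 methyl 3-(2,4-dimethoxy-6-methylphenyl)-3-oxopropanoate
Product: 16 dimethyl 4-(2,4-dimethoxy-6-methylbenzoyl)-3-methoxy-5-(2-methoxy-2-oxoethyl)phthalate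
Conditions: CsF, MeCN, 80 °C
Reagents that add atoms: none
Why: Fluoride-induced elimination gives the 3-methoxyaryne, which should undergo acyl-alkylation with the β-keto ester: C-arylation at C5 (the aryne carbon remote from the methoxy group, also para to an ester), attack of the C4 aryl anion on the ketone and fragmentation of the benzocyclobutenoxide, so that the aroyl group ends ortho to the methoxy group.

Step 10
Reactants: 16 dimethyl 4-(2,4-dimethoxy-6-methylbenzoyl)-3-methoxy-5-(2-methoxy-2-oxoethyl)phthalate; 17 tert-butyl acetate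
Product: 19 methyl 2-[6-(2,4-dimethoxy-6-methylbenzoyl)-7-methoxy-1,3-dioxo-2,3-dihydro-1H-inden-5-yl]acetate, via tert-butyl 1,3-dioxoindane-2-carboxylate 18 (not isolated)
Conditions: LiN(SiMe3)2 (1.05 equiv), THF, −78 °C; LiCH2CO2t-Bu (from 17 and LiN(SiMe3)2, 3 equiv), −78 °C → 50 °C; 1 M HCl work-up; then CF3CO2H, CH2Cl2, rt
Reagents that add atoms: none
Why: Crossed Claisen condensation at the less hindered aryl ester followed by Dieckmann-type closure onto its neighbour should give 18, whose tert-butyl ester is cleaved by trifluoroacetic acid with spontaneous decarboxylation; prior deprotonation of the arylacetate arm shields it, no neutral acetate electrophile is present, the tetra-ortho-substituted diaryl ketone is inert and the methyl arylacetate survives the acid.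

Step 11
Reactants: 19 methyl 2-[6-(2,4-dimethoxy-6-methylbenzoyl)-7-methoxy-1,3-dioxo-2,3-dihydro-1H-inden-5-yl]acetate
Product: 21 methyl 2-[6-(2,4-dimethoxy-6-methylbenzoyl)-7-methoxy-1,2,3-trioxo-2,3-dihydro-1H-inden-5-yl]acetate, via trione hydrate 20 (not isolated)
Conditions: SeO2 (1.2 equiv), dioxane/H2O, 90 °C; then PhCl, reflux, Dean–Stark
Reagents that add atoms: selenium dioxide, O=[Se]=O
Why: Riley oxidation of the doubly activated C2 methylene, far more reactive than the arylacetate or aryl methyl groups, should give the ninhydrin-type hydrate 20, which loses water on azeotropic distillation to the anhydrous vicinal tricarbonyl.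

Step 12
Reactants: 21 methyl 2-[6-(2,4-dimethoxy-6-methylbenzoyl)-7-methoxy-1,2,3-trioxo-2,3-dihydro-1H-inden-5-yl]acetate; 22 diazomethane
Product: 25 methyl 2-[3-(2,4-dimethoxy-6-methylbenzoyl)-4,7-dimethoxy-5,8-dioxo-5,8-dihydronaphthalen-2-yl]acetate, via diazonium betaine 23 (not isolated), via 2-hydroxyquinone 24 (not isolated)
Conditions: CH2N2 (about 2.2 equiv in Et2O: one equivalent for the insertion, one for the O-methylation), CH2Cl2, −78 °C → 0 °C; AcOH quench
Reagents that add atoms: diazomethane (second equivalent, supplies the O-methyl carbon at C2), C=[N+]=[N-]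
Why: The first molecule of diazomethane should add through carbon to the central C2 carbonyl of 21, the most electrophilic site of the vicinal tricarbonyl, to give betaine 23; a 1,2-shift of a flanking acyl carbon to the CH2 group with loss of N2 then gives the naphthalene-1,2,4-trione, which enolises toward C2 (24), and this acidic enol is O-methylated by a second molecule of diazomethane, again with loss of N2. The closest known reaction type is the diazoalkane homologation of ketones (Büchner–Curtius–Schlotterbeck reaction) as applied to indane-1,2,3-triones to give 2-hydroxy-1,4-naphthoquinones, together with the familiar diazomethane methylation of acidic enols. No ring is closed by cyclisation: the five-membered ring is enlarged to six-membered ring C by migration, so no ring-closure geometry applies, and no stereocentre is formed. The step needs the acyl carbon on the methoxy side (indane C1, the future C4) to migrate instead of indane C3; the ortho methoxy group and the para CH2 arm make that acyl group the more electron-rich and so the better migrating group, while the other sits para to the electron-withdrawing aroyl group, which is an expected preference and not a certainty. Chemoselectivity rests on the hindered diaryl ketone and the esters being inert to diazomethane and on limiting the reagent at low temperature so that the product quinone is not consumed by dipolar cycloaddition.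

Step 13
Reactants: 25 methyl 2-[3-(2,4-dimethoxy-6-methylbenzoyl)-4,7-dimethoxy-5,8-dioxo-5,8-dihydronaphthalen-2-yl]acetate
Product: 28 2-[3-(2,4-dimethoxy-6-methylbenzoyl)-4,5,7,8-tetramethoxynaphthalen-2-yl]acetic acid, via hydroquinone 26 (not isolated), via tetramethoxy methyl ester 27 (not isolated)
Conditions: Na2S2O4, Bu4NBr (cat.), THF/H2O, rt; KOH (aq), Me2SO4, rt, N2; then KOH, MeOH, 60 °C; HCl work-up
Reagents that add atoms: dimethyl sulfate, COS(=O)(=O)OC; potassium hydroxide, [K+].[OH-]
Why: Dithionite reduces the quinone to hydroquinone 26, Williamson methylation under phase-transfer conditions gives the dimethyl ether 27 (the same ether would arise from any 4-methoxy-1,2-quinone tautomer formed in step 12), and added hydroxide then saponifies the unhindered arylacetate ester.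

Step 14
Reactants: 28 2-[3-(2,4-dimethoxy-6-methylbenzoyl)-4,5,7,8-tetramethoxynaphthalen-2-yl]acetic acid; 3 1-methoxy-1,3-bis(trimethylsilyloxy)buta-1,3-diene
Product: 30 methyl 6-[3-(2,4-dimethoxy-6-methylbenzoyl)-4,5,7,8-tetramethoxynaphthalen-2-yl]-3,5-dioxohexanoate, via acid chloride 29 (not isolated)
Conditions: 1-chloro-N,N,2-trimethylprop-1-en-1-amine, CH2Cl2, 0 °C → rt; then 3 (2 equiv), CH2Cl2, −78 °C → rt; aq. NH4Cl, 1 M HCl
Reagents that add atoms: 1-chloro-N,N,2-trimethylprop-1-en-1-amine, CC(C)=C(Cl)N(C)C (supplies only the chlorine of 29; nothing remains in 30)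
Why: The acid chloride is formed under neutral conditions and should acylate the terminal carbon of the bis-silyl dienolate without catalyst (vinylogous Claisen-type acylation of a 1,3-bis-silyl enol ether), hydrolytic work-up giving the 3,5-dioxo ester; the absence of base avoids ketene formation and the masked quinone cannot act as dienophile or Michael acceptor.

Step 15
Reactants: 30 methyl 6-[3-(2,4-dimethoxy-6-methylbenzoyl)-4,5,7,8-tetramethoxynaphthalen-2-yl]-3,5-dioxohexanoate
Product: 31 6-{[3-(2,4-dimethoxy-6-methylbenzoyl)-4,5,7,8-tetramethoxynaphthalen-2-yl]methyl}-4-hydroxy-2H-pyran-2-one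
Conditions: DBU, toluene, 60 °C; then 1 M HCl
Reagents that add atoms: none
Why: Base-mediated lactonisation (the enol oxygen of the C5 ketone attacks the ester carbonyl, 6-exo-trig) with loss of methanol is the standard closure of 3,5-dioxo esters to 6-substituted 4-hydroxy-2-pyranones, and the hindered diaryl ketone should not undergo aldol reaction.

Step 16
Reactants: 31 6-{[3-(2,4-dimethoxy-6-methylbenzoyl)-4,5,7,8-tetramethoxynaphthalen-2-yl]methyl}-4-hydroxy-2H-pyran-2-one
Product: 33 6-(2,4-dihydroxy-6-methylbenzoyl)-2,5-dihydroxy-7-[(4-hydroxy-2-oxo-2H-pyran-6-yl)methyl]naphthalene-1,4-dione (target), via naphthalenetriol 32 (not isolated)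
Conditions: BBr3 (excess), CH2Cl2, −78 °C → rt; then H2O, EtOAc, air, rt
Reagents that add atoms: none
Why: Boron tribromide should cleave all six aryl methyl ethers (those ortho to the ketone with chelation assistance), and the liberated 1,2,4-trihydroxynaphthalene unit of 32 is autoxidised by air on work-up to the 2-hydroxy-1,4-quinone, the preferred tautomer.

**Compound list**

1 | methyl acetoacetate | COC(=O)CC(C)=O | starting material
2 | methyl 3-(trimethylsilyloxy)but-2-enoate (isomer mixture) | COC(=O)C=C(C)O[Si](C)(C)C | intermediate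
3 | 1-methoxy-1,3-bis(trimethylsilyloxy)buta-1,3-diene | COC(O[Si](C)(C)C)=CC(=C)O[Si](C)(C)C | intermediate
4 | dimethyl acetylenedicarboxylate | COC(=O)C#CC(=O)OC | starting material
5 | dimethyl 3,5-dihydroxyphthalate | COC(=O)c1cc(O)cc(O)c1C(=O)OC | intermediate
6 | dimethyl 3,5-dihydroxy-4-iodophthalate | COC(=O)c1cc(O)c(I)c(O)c1C(=O)OC | intermediate
7 | dimethyl 3-hydroxy-4-iodo-5-(methoxymethoxy)phthalate | COCOc1cc(C(=O)OC)c(C(=O)OC)c(O)c1I | intermediate
8 | dimethyl 4-iodo-3-methoxy-5-(methoxymethoxy)phthalate | COCOc1cc(C(=O)OC)c(C(=O)OC)c(OC)c1I | intermediate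
9 | dimethyl 5-hydroxy-4-iodo-3-methoxyphthalate | Oc1cc(C(=O)OC)c(C(=O)OC)c(OC)c1I | intermediate
10 | dimethyl 4-iodo-3-methoxy-5-(trimethylsilyloxy)phthalate | C[Si](C)(C)Oc1cc(C(=O)OC)c(C(=O)OC)c(OC)c1I | intermediate
11 | lithium 3-methoxy-4,5-bis(methoxycarbonyl)-2-(trimethylsilyl)phenolate | [Li+].[O-]c1cc(C(=O)OC)c(C(=O)OC)c(OC)c1[Si](C)(C)C | intermediate
12 | dimethyl 3-methoxy-5-{[(trifluoromethyl)sulfonyl]oxy}-4-(trimethylsilyl)phthalate | COC(=O)c1cc(OS(=O)(=O)C(F)(F)F)c([Si](C)(C)C)c(OC)c1C(=O)OC | intermediate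
13 | 3,5-dimethoxytoluene | Cc1cc(OC)cc(OC)c1 | starting material
14 | methyl 3-chloro-3-oxopropanoate | COC(=O)CC(Cl)=O | starting material
15 | methyl 3-(2,4-dimethoxy-6-methylphenyl)-3-oxopropanoate | COC(=O)CC(=O)c1c(C)cc(OC)cc1OC | intermediate
16 | dimethyl 4-(2,4-dimethoxy-6-methylbenzoyl)-3-methoxy-5-(2-methoxy-2-oxoethyl)phthalate | COC(=O)Cc1cc(C(=O)OC)c(C(=O)OC)c(OC)c1C(=O)c1c(C)cc(OC)cc1OC | intermediate
17 | tert-butyl acetate | CC(=O)OC(C)(C)C | starting material
18 | tert-butyl 5-(2,4-dimethoxy-6-methylbenzoyl)-4-methoxy-6-(2-methoxy-2-oxoethyl)-1,3-dioxo-2,3-dihydro-1H-indene-2-carboxylate | COC(=O)Cc1cc2c(c(OC)c1C(=O)c1c(C)cc(OC)cc1OC)C(=O)C(C(=O)OC(C)(C)C)C2=O | intermediate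
19 | methyl 2-[6-(2,4-dimethoxy-6-methylbenzoyl)-7-methoxy-1,3-dioxo-2,3-dihydro-1H-inden-5-yl]acetate | COC(=O)Cc1cc2c(c(OC)c1C(=O)c1c(C)cc(OC)cc1OC)C(=O)CC2=O | intermediate
20 | methyl 2-[6-(2,4-dimethoxy-6-methylbenzoyl)-2,2-dihydroxy-7-methoxy-1,3-dioxo-2,3-dihydro-1H-inden-5-yl]acetate | COC(=O)Cc1cc2c(c(OC)c1C(=O)c1c(C)cc(OC)cc1OC)C(=O)C(O)(O)C2=O | intermediate
21 | methyl 2-[6-(2,4-dimethoxy-6-methylbenzoyl)-7-methoxy-1,2,3-trioxo-2,3-dihydro-1H-inden-5-yl]acetate | COC(=O)Cc1cc2c(c(OC)c1C(=O)c1c(C)cc(OC)cc1OC)C(=O)C(=O)C2=O | intermediate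
22 | diazomethane | C=[N+]=[N-] | starting material
23 | methyl 2-[2-(diazoniomethyl)-6-(2,4-dimethoxy-6-methylbenzoyl)-7-methoxy-2-oxido-1,3-dioxo-2,3-dihydro-1H-inden-5-yl]acetate | COC(=O)Cc1cc2c(c(OC)c1C(=O)c1c(C)cc(OC)cc1OC)C(=O)C([O-])(C[N+]#N)C2=O | intermediate
24 | methyl 2-[3-(2,4-dimethoxy-6-methylbenzoyl)-7-hydroxy-4-methoxy-5,8-dioxo-5,8-dihydronaphthalen-2-yl]acetate | COC(=O)Cc1cc2c(c(OC)c1C(=O)c1c(C)cc(OC)cc1OC)C(=O)C=C(O)C2=O | intermediate
25 | methyl 2-[3-(2,4-dimethoxy-6-methylbenzoyl)-4,7-dimethoxy-5,8-dioxo-5,8-dihydronaphthalen-2-yl]acetate | COC(=O)Cc1cc2c(c(OC)c1C(=O)c1c(C)cc(OC)cc1OC)C(=O)C=C(OC)C2=O | intermediate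
26 | methyl 2-[3-(2,4-dimethoxy-6-methylbenzoyl)-5,8-dihydroxy-4,7-dimethoxynaphthalen-2-yl]acetate | COC(=O)Cc1cc2c(O)c(OC)cc(O)c2c(OC)c1C(=O)c1c(C)cc(OC)cc1OC | intermediate
27 | methyl 2-[3-(2,4-dimethoxy-6-methylbenzoyl)-4,5,7,8-tetramethoxynaphthalen-2-yl]acetate | COC(=O)Cc1cc2c(OC)c(OC)cc(OC)c2c(OC)c1C(=O)c1c(C)cc(OC)cc1OC | intermediate
28 | 2-[3-(2,4-dimethoxy-6-methylbenzoyl)-4,5,7,8-tetramethoxynaphthalen-2-yl]acetic acid | OC(=O)Cc1cc2c(OC)c(OC)cc(OC)c2c(OC)c1C(=O)c1c(C)cc(OC)cc1OC | intermediate
29 | 2-[3-(2,4-dimethoxy-6-methylbenzoyl)-4,5,7,8-tetramethoxynaphthalen-2-yl]acetyl chloride | ClC(=O)Cc1cc2c(OC)c(OC)cc(OC)c2c(OC)c1C(=O)c1c(C)cc(OC)cc1OC | intermediate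
30 | methyl 6-[3-(2,4-dimethoxy-6-methylbenzoyl)-4,5,7,8-tetramethoxynaphthalen-2-yl]-3,5-dioxohexanoate | COC(=O)CC(=O)CC(=O)Cc1cc2c(OC)c(OC)cc(OC)c2c(OC)c1C(=O)c1c(C)cc(OC)cc1OC | intermediate
31 | 6-{[3-(2,4-dimethoxy-6-methylbenzoyl)-4,5,7,8-tetramethoxynaphthalen-2-yl]methyl}-4-hydroxy-2H-pyran-2-one | O=c1cc(O)cc(Cc2cc3c(OC)c(OC)cc(OC)c3c(OC)c2C(=O)c2c(C)cc(OC)cc2OC)o1 | intermediate
32 | 6-{[3-(2,4-dihydroxy-6-methylbenzoyl)-4,5,7,8-tetrahydroxynaphthalen-2-yl]methyl}-4-hydroxy-2H-pyran-2-one | O=c1cc(O)cc(Cc2cc3c(O)c(O)cc(O)c3c(O)c2C(=O)c2c(C)cc(O)cc2O)o1 | intermediate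
33 | 6-(2,4-dihydroxy-6-methylbenzoyl)-2,5-dihydroxy-7-[(4-hydroxy-2-oxo-2H-pyran-6-yl)methyl]naphthalene-1,4-dione | Cc1cc(O)cc(O)c1C(=O)c1c(Cc2cc(O)cc(=O)o2)cc2c(c1O)C(=O)C=C(O)C2=O | target

**Step count.** Total: 16 steps. Longest linear sequence: 15 steps (steps 1–7, then 9–16); step 8 is a one-step branch.

**The three steps most likely to fail**

1. Step 12 (diazomethane insertion). The wrong flanking acyl carbon may shift, the betaine may close to a spiro-epoxide instead of rearranging, or surplus reagent may add to the newly formed quinone. The fallback moves the insertion to an earlier, simpler and more strongly biased substrate and introduces the two side arms last. It sets out from 8. Condensation with lithium tert-butyl acetate as in step 10, with the tert-butyl ester then removed by heating in wet toluene at 110 °C (loss of tert-butanol and CO2 by way of the acylketene) in place of acid so that the MOM ether survives, would give 6-iodo-7-methoxy-5-(methoxymethoxy)indane-1,3-dione F1. SeO2 oxidation (buffered with pyridine to spare the acetal) and dehydration as in step 11 would give trione F2, and diazomethane (two equivalents, as in step 12) would give 6-iodo-2,5-dimethoxy-7-(methoxymethoxy)naphthalene-1,4-dione F3. In F2 the acyl carbon that has to migrate is conjugated with both an ortho and a para oxygen donor, and any minor isomer is removed on a cheap intermediate. Reductive methylation (Na2S2O4; Me2SO4, KOH) would give 6-iodo-1,2,4,5-tetramethoxy-7-(methoxymethoxy)naphthalene F4, and HCl in MeOH the naphthol 3-iodo-4,5,7,8-tetramethoxynaphthalen-2-ol F5. The silylation, retro-Brook shift and triflation of step 7 (no ester is present now) would give 4,5,7,8-tetramethoxy-3-(trimethylsilyl)naphthalen-2-yl trifluoromethanesulfonate F6. Its CsF-induced acyl-alkylation with 15 returns to the route at 27, which is saponified to 28 as in the last stage of step 13.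

2. Step 9 (aryne acyl-alkylation). After C-arylation the aryl anion may be protonated faster than it adds to the doubly ortho-substituted ketone, so that the sequence stops at simple α-arylation. The fallback builds the two arms one after the other without an aryne and sets out from 8. Iodine–magnesium exchange (Me2CHMgCl·LiCl, THF, −40 °C, esters tolerated) and addition to commercial 2,4-dimethoxy-6-methylbenzaldehyde would give the racemic carbinol dimethyl 4-[(2,4-dimethoxy-6-methylphenyl)(hydroxy)methyl]-3-methoxy-5-(methoxymethoxy)phthalate F7. Dess–Martin periodinane would oxidise it to ketone F8, HCl in MeOH would free the phenol F9, and Tf2O with pyridine would give aryl triflate F10. Malonate α-arylation catalysed by Pd(OAc)2 with P(t-Bu)3·HBF4 and K3PO4 in toluene, using tert-butyl methyl malonate, would give the racemic aryl malonate F11. CF3CO2H followed by warming removes the tert-butyl ester with decarboxylation and returns to the route at 16.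

3. Step 7 (silyl shift in the presence of two methyl esters). n-BuLi or the aryllithium may attack an ester before the silyl group has moved from oxygen to carbon. The fallback replaces the oxygen-to-carbon migration by direct C-silylation of an ester-tolerant arylmagnesium species and sets out from 8. Exchange with Me2CHMgCl·LiCl (THF, −40 °C) and trapping with Me3SiOTf would give dimethyl 3-methoxy-5-(methoxymethoxy)-4-(trimethylsilyl)phthalate F12. Mild acetal cleavage (pyridinium p-toluenesulfonate, MeOH, 50 °C) would give dimethyl 5-hydroxy-3-methoxy-4-(trimethylsilyl)phthalate F13, and Tf2O with pyridine at 0 °C returns to the route at 12.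

**Further compounds**

F1 | step 12 | 6-iodo-7-methoxy-5-(methoxymethoxy)-1H-indene-1,3(2H)-dione | COCOc1cc2c(c(OC)c1I)C(=O)CC2=O
F2 | step 12 | 6-iodo-7-methoxy-5-(methoxymethoxy)-1H-indene-1,2,3-trione | COCOc1cc2c(c(OC)c1I)C(=O)C(=O)C2=O
F3 | step 12 | 6-iodo-2,5-dimethoxy-7-(methoxymethoxy)naphthalene-1,4-dione | COCOc1cc2c(c(OC)c1I)C(=O)C=C(OC)C2=O
F4 | step 12 | 6-iodo-1,2,4,5-tetramethoxy-7-(methoxymethoxy)naphthalene | COCOc1cc2c(OC)c(OC)cc(OC)c2c(OC)c1I
F5 | step 12 | 3-iodo-4,5,7,8-tetramethoxynaphthalen-2-ol | Oc1cc2c(OC)c(OC)cc(OC)c2c(OC)c1I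
F6 | step 12 | 4,5,7,8-tetramethoxy-3-(trimethylsilyl)naphthalen-2-yl trifluoromethanesulfonate | COc1cc(OC)c2c(OC)c([Si](C)(C)C)c(OS(=O)(=O)C(F)(F)F)cc2c1OC
F7 | step 9 | dimethyl 4-[(2,4-dimethoxy-6-methylphenyl)(hydroxy)methyl]-3-methoxy-5-(methoxymethoxy)phthalate (racemic) | COCOc1cc(C(=O)OC)c(C(=O)OC)c(OC)c1C(O)c1c(C)cc(OC)cc1OC
F8 | step 9 | dimethyl 4-(2,4-dimethoxy-6-methylbenzoyl)-3-methoxy-5-(methoxymethoxy)phthalate | COCOc1cc(C(=O)OC)c(C(=O)OC)c(OC)c1C(=O)c1c(C)cc(OC)cc1OC
F9 | step 9 | dimethyl 4-(2,4-dimethoxy-6-methylbenzoyl)-5-hydroxy-3-methoxyphthalate | Oc1cc(C(=O)OC)c(C(=O)OC)c(OC)c1C(=O)c1c(C)cc(OC)cc1OC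
F10 | step 9 | dimethyl 4-(2,4-dimethoxy-6-methylbenzoyl)-3-methoxy-5-{[(trifluoromethyl)sulfonyl]oxy}phthalate | COC(=O)c1cc(OS(=O)(=O)C(F)(F)F)c(C(=O)c2c(C)cc(OC)cc2OC)c(OC)c1C(=O)OC
F11 | step 9 | 1-tert-butyl 3-methyl 2-[2-(2,4-dimethoxy-6-methylbenzoyl)-3-methoxy-4,5-bis(methoxycarbonyl)phenyl]propanedioate (racemic) | COC(=O)C(C(=O)OC(C)(C)C)c1cc(C(=O)OC)c(C(=O)OC)c(OC)c1C(=O)c1c(C)cc(OC)cc1OC
F12 | step 7 | dimethyl 3-methoxy-5-(methoxymethoxy)-4-(trimethylsilyl)phthalate | COCOc1cc(C(=O)OC)c(C(=O)OC)c(OC)c1[Si](C)(C)C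
F13 | step 7 | dimethyl 5-hydroxy-3-methoxy-4-(trimethylsilyl)phthalate | Oc1cc(C(=O)OC)c(C(=O)OC)c(OC)c1[Si](C)(C)C
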